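The route rests on opening quinone ring B (C1, C2, C3, C4, C4a, C8a) at C2–C3. C3 is the α-carbon of the C4 carbonyl and C2 carries the carbinol carbon C1′. Ring B at the naphthol level is therefore an isomer of a silyl enol ether (C4=C3) sitting ortho to a propargylic silyl ether (C1≡C2–C1′) on the protected ring A. A cationic gold catalyst joins C3 to C2 (6-endo-dig) and aromatises. This builds ring B, places the side chain at C2 and leaves the (R)-centre, set earlier by ynone transfer hydrogenation, untouched. Oxygenation at C1, unmasking and selective acylation of the C1′ hydroxyl follow.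

Key step: step 9

Remark: the target's numbering is used throughout (ring B = C1, C2, C3, C4, C4a, C8a; ring A = C4a, C5–C8, C8a; side chain C1′–C5′). The stereocentre C1′ of the target is (R).

Step 1
Reactants: 1 bromohydroquinone (2-bromobenzene-1,4-diol)
Product: 2 2-bromo-1,4-bis(methoxymethoxy)benzene
Conditions: NaH, MOMCl, DMF, 0 °C → rt
Reagents that add atoms: chloromethyl methyl ether (MOMCl), COCCl
Why: Williamson-type O-alkylation of both phenoxides installs MOM acetals that later direct the lithiation, survive palladium, gold and aerobic oxidation chemistry, and leave in dilute acid.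

Step 2
Reactants: 2 2-bromo-1,4-bis(methoxymethoxy)benzene; 3 N-methoxy-N-methylacetamide
Product: 5 1-[2-bromo-3,6-bis(methoxymethoxy)phenyl]ethan-1-one, via aryllithium 4 (not isolated)
Conditions: LiN(i-Pr)2, THF, −78 °C; then 3, −78 °C; AcOH quench
Reagents that add atoms: none
Why: Directed ortho-metalation followed by a Weinreb ketone synthesis: LiN(i-Pr)2 removes only the proton flanked by bromine and an OMOM group, the lithio bromide is held at −78 °C so that LiBr is not lost, and the Weinreb amide stops at the methyl ketone.

Step 3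
Reactants: 6 4-methylpent-3-enoic acid
Product: 7 N-methoxy-N,4-dimethylpent-3-enamide
Conditions: MeNH(OMe)·HCl, Et3N, DCC, CH2Cl2, 0 °C → rt
Reagents that add atoms: N,O-dimethylhydroxylamine hydrochloride, CNOC.Cl
Why: Carbodiimide-mediated amide coupling runs under near-neutral conditions that keep the β,γ-alkene out of conjugation.

Step 4
Reactants: 7 N-methoxy-N,4-dimethylpent-3-enamide; 8 trimethylsilylacetylene
Product: 10 6-methyl-1-(trimethylsilyl)hept-5-en-1-yn-3-one, via lithium acetylide 9 (not isolated)
Conditions: 8, n-BuLi, THF, −78 °C; then 7, −78 → −20 °C; AcOH quench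
Reagents that add atoms: none
Why: Weinreb ketone synthesis with a lithium acetylide gives the ynone without over-addition, and the cold acetic acid quench avoids base-induced migration of the β,γ-alkene.

Step 5
Reactants: 10 6-methyl-1-(trimethylsilyl)hept-5-en-1-yn-3-one
Product: 11 (3R)-6-methyl-1-(trimethylsilyl)hept-5-en-1-yn-3-ol
Conditions: Ru[(R,R)-TsDPEN](p-cymene) (1 mol %), i-PrOH, rt
Reagents that add atoms: none
Why: Noyori asymmetric transfer hydrogenation of an α,β-acetylenic ketone: the (R,R)-configured ruthenium amido complex passes hydride and proton through a six-membered transition state in which the alkynyl group takes the place usually held by an aryl group, which sets C1′ as (R), and the base-free medium spares the alkyne, the alkene and the acidic methylene group.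

Step 6
Reactants: 11 (3R)-6-methyl-1-(trimethylsilyl)hept-5-en-1-yn-3-ol
Product: 12 (3R)-6-methylhept-5-en-1-yn-3-ol
Conditions: K2CO3 (cat.), MeOH, 0 °C → rt
Reagents that add atoms: none
Why: Carbonate-catalysed methanolysis of the C(sp)–Si bond (protiodesilylation) is specific for the alkynylsilane and does not touch the carbinol centre.

Step 7
Reactants: 5 1-[2-bromo-3,6-bis(methoxymethoxy)phenyl]ethan-1-one; 12 (3R)-6-methylhept-5-en-1-yn-3-ol
Product: 13 1-{2-[(3R)-3-hydroxy-6-methylhept-5-en-1-yn-1-yl]-3,6-bis(methoxymethoxy)phenyl}ethan-1-one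
Conditions: PdCl2(PhCN)2 (3 mol %), P(t-Bu)3·HBF4 (6 mol %), CuI (2 mol %), i-Pr2NH, dioxane, rt → 45 °C
Reagents that add atoms: none
Why: Sonogashira coupling: the ortho acetyl group speeds oxidative addition of zerovalent palladium into the hindered C–Br bond, the bulky electron-rich phosphine allows a low temperature, and the free propargylic alcohol is tolerated.

Step 8
Reactants: 13 1-{2-[(3R)-3-hydroxy-6-methylhept-5-en-1-yn-1-yl]-3,6-bis(methoxymethoxy)phenyl}ethan-1-one
Product: 14 TBS enol ether of 13 with the C1′ hydroxyl as TBS ether: 2-[1-(tert-butyldimethylsilyloxy)ethenyl]-3-[(3R)-3-(tert-butyldimethylsilyloxy)-6-methylhept-5-en-1-yn-1-yl]-1,4-bis(methoxymethoxy)benzene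
Conditions: TBSOTf (2.5 equiv), Et3N, CH2Cl2, 0 °C
Reagents that add atoms: tert-butyldimethylsilyl triflate (TBSOTf), CC(C)(C)[Si](C)(C)OS(=O)(=O)C(F)(F)F
Why: Soft enolisation and O-silylation with a silyl triflate and an amine turn the methyl ketone into its only possible silyl enol ether and protect the C1′ hydroxyl in the same operation, without a base strong enough to touch the propargylic C–H.

Step 9
Reactants: 14 bis-silylated alkynyl enol ether
Product: 15 4-(tert-butyldimethylsilyloxy)-2-[(1R)-1-(tert-butyldimethylsilyloxy)-4-methylpent-3-en-1-yl]-5,8-bis(methoxymethoxy)naphthalene (target numbering; C1–H and C3–H)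
Conditions: [(JohnPhos)Au(NCMe)]SbF6 (3 mol %), 4 Å MS, CH2Cl2, −20 °C → rt
Reagents that add atoms: none
Why: The cationic monovalent gold centre binds the C1≡C2 alkyne, the methylene carbon C3 of the silyl enol ether attacks C2 anti to gold, the silyloxocarbenium ion loses a C3 proton, and protodeauration at C1 releases aromatic ring B and the catalyst, so the step is a pure isomerisation. The closest known reaction type is the π-acid-catalysed cycloisomerisation of ortho-alkynylaryl silyl enol ethers to 1-silyloxynaphthalenes (a Conia-ene-type carbocyclisation). Ring B closes in the 6-endo-dig mode, whereas the 5-exo-dig alternative (attack at C1) would give a cross-conjugated alkylidene-indene without aromatic gain and is disfavoured by the bulky biaryl phosphine, which biases such closures toward the endo mode, and by the irreversible aromatisation that drains the 6-endo path. No stereocentre is created, and the (R)-centre at C1′ stays a spectator because the C1′–O bond is never ionised and C1′–H is never removed, unlike in base-mediated routes through allenes. Chemoselectivity is needed against the prenyl alkene (a 1,5-enyne relationship), the neighbouring C8 acetal oxygen and propargylic migration; the enol ether is by far the strongest π-nucleophile present and is held next to the alkyne by ring A, and a silyl ether at C1′ cannot undergo the acyloxy shift of a propargylic ester, which is why acylation is left to the end. Low temperature, molecular sieves and the robust TBS enol ether suppress hydrolysis to the ketone and carbonyl-oxygen attack on the alkyne.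

Step 10
Reactants: 15 silyloxynaphthalene
Product: 17 2-[(1R)-1-(tert-butyldimethylsilyloxy)-4-methylpent-3-en-1-yl]-5,8-bis(methoxymethoxy)naphthalene-1,4-dione, via naphthol 16 (not isolated)
Conditions: Bu4NF (1 equiv), AcOH, THF, −20 °C; then Co(salen) (10 mol %), O2 (1 atm), MeCN, rt
Reagents that add atoms: dioxygen, O=O
Why: Buffered fluoride cleaves the aryl silyl ether far faster than the hindered secondary alkyl TBS ether, and the electron-rich 1-naphthol with a free para position (C1–H) is taken to the para-quinone by cobalt–salen-catalysed aerobic phenol oxygenation, which leaves the trisubstituted alkene and the MOM-blocked ring A untouched.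

Step 11
Reactants: 17 protected quinone
Product: 18 5,8-dihydroxy-2-[(1R)-1-hydroxy-4-methylpent-3-en-1-yl]naphthalene-1,4-dione
Conditions: 2 M aq. HCl, THF, 40 °C, argon, dark
Reagents that add atoms: none
Why: Acid hydrolysis of the two aryl MOM acetals (the freed phenols are captured in hydrogen bonds to the peri carbonyl groups) and of the TBS ether unmasks the naphthazarin core, while C1′ next to the electron-poor quinone does not ionise and keeps its configuration.

Step 12
Reactants: 19 2,3-dimethylbuta-1,3-diene
Product: 20 3,4-dimethylpent-3-enoic acid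
Conditions: Pd(OAc)2 (1 mol %), Xantphos (2 mol %), PhCO2H (10 mol %), CO (40 bar), H2O, dioxane, 100 °C
Reagents that add atoms: carbon monoxide, [C-]#[O+]; water, O
Why: Palladium-catalysed hydroxycarbonylation of a 1,3-diene: Pd–H adds to a terminal carbon, CO inserts at the unhindered CH2 end of the 1,1,2-trimethylallyl complex and water releases the β,γ-unsaturated acid, whose tetrasubstituted alkene resists further Pd–H isomerisation.

Step 13
Reactants: 18 5,8-dihydroxy-2-[(1R)-1-hydroxy-4-methylpent-3-en-1-yl]naphthalene-1,4-dione; 20 3,4-dimethylpent-3-enoic acid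
Product: 21 (1R)-1-(5,8-dihydroxy-1,4-dioxo-1,4-dihydronaphthalen-2-yl)-4-methylpent-3-en-1-yl 3,4-dimethylpent-3-enoate (target)
Conditions: DCC, DMAP (cat.), CH2Cl2, 0 °C → rt, dark
Reagents that add atoms: none
Why: Steglich esterification: both phenolic hydroxyls are locked in strong hydrogen bonds to the quinone carbonyls and are poor nucleophiles, so only the C1′ hydroxyl is acylated, with retention because the C1′–O bond is not touched, and the tetrasubstituted β,γ-alkene of the acid has no drive to move into conjugation.

Compound list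
1 | bromohydroquinone (2-bromobenzene-1,4-diol) | Oc1ccc(O)c(Br)c1 | starting material
2 | 2-bromo-1,4-bis(methoxymethoxy)benzene | COCOc1ccc(OCOC)c(Br)c1 | intermediate
3 | N-methoxy-N-methylacetamide | CC(=O)N(C)OC | starting material
4 | [2-bromo-3,6-bis(methoxymethoxy)phenyl]lithium | [Li]c1c(Br)c(OCOC)ccc1OCOC | intermediate
5 | 1-[2-bromo-3,6-bis(methoxymethoxy)phenyl]ethan-1-one | CC(=O)c1c(Br)c(OCOC)ccc1OCOC | intermediate
6 | 4-methylpent-3-enoic acid | CC(C)=CCC(=O)O | starting material
7 | N-methoxy-N,4-dimethylpent-3-enamide | CC(C)=CCC(=O)N(C)OC | intermediate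
8 | trimethylsilylacetylene | C#C[Si](C)(C)C | starting material
9 | lithium (trimethylsilyl)acetylide | [Li]C#C[Si](C)(C)C | intermediate
10 | 6-methyl-1-(trimethylsilyl)hept-5-en-1-yn-3-one | CC(C)=CCC(=O)C#C[Si](C)(C)C | intermediate
11 | (3R)-6-methyl-1-(trimethylsilyl)hept-5-en-1-yn-3-ol | CC(C)=CC[C@@H](O)C#C[Si](C)(C)C | intermediate
12 | (3R)-6-methylhept-5-en-1-yn-3-ol | CC(C)=CC[C@@H](O)C#C | intermediate
13 | 1-{2-[(3R)-3-hydroxy-6-methylhept-5-en-1-yn-1-yl]-3,6-bis(methoxymethoxy)phenyl}ethan-1-one | CC(C)=CC[C@@H](O)C#Cc1c(OCOC)ccc(OCOC)c1C(C)=O | intermediate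
14 | 2-[1-(tert-butyldimethylsilyloxy)ethenyl]-3-[(3R)-3-(tert-butyldimethylsilyloxy)-6-methylhept-5-en-1-yn-1-yl]-1,4-bis(methoxymethoxy)benzene | CC(C)=CC[C@@H](O[Si](C)(C)C(C)(C)C)C#Cc1c(OCOC)ccc(OCOC)c1C(=C)O[Si](C)(C)C(C)(C)C | intermediate
15 | 4-(tert-butyldimethylsilyloxy)-2-[(1R)-1-(tert-butyldimethylsilyloxy)-4-methylpent-3-en-1-yl]-5,8-bis(methoxymethoxy)naphthalene (target numbering) | CC(C)=CC[C@@H](O[Si](C)(C)C(C)(C)C)c1cc(O[Si](C)(C)C(C)(C)C)c2c(OCOC)ccc(OCOC)c2c1 | intermediate
16 | 2-[(1R)-1-(tert-butyldimethylsilyloxy)-4-methylpent-3-en-1-yl]-5,8-bis(methoxymethoxy)naphthalen-4-ol (target numbering) | CC(C)=CC[C@@H](O[Si](C)(C)C(C)(C)C)c1cc(O)c2c(OCOC)ccc(OCOC)c2c1 | intermediate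
17 | 2-[(1R)-1-(tert-butyldimethylsilyloxy)-4-methylpent-3-en-1-yl]-5,8-bis(methoxymethoxy)naphthalene-1,4-dione | CC(C)=CC[C@@H](O[Si](C)(C)C(C)(C)C)C1=CC(=O)c2c(OCOC)ccc(OCOC)c2C1=O | intermediate
18 | 5,8-dihydroxy-2-[(1R)-1-hydroxy-4-methylpent-3-en-1-yl]naphthalene-1,4-dione | CC(C)=CC[C@@H](O)C1=CC(=O)c2c(O)ccc(O)c2C1=O | intermediate
19 | 2,3-dimethylbuta-1,3-diene | C=C(C)C(C)=C | starting material
20 | 3,4-dimethylpent-3-enoic acid | CC(C)=C(C)CC(=O)O | intermediate
21 | (1R)-1-(5,8-dihydroxy-1,4-dioxo-1,4-dihydronaphthalen-2-yl)-4-methylpent-3-en-1-yl 3,4-dimethylpent-3-enoate | CC(C)=CC[C@@H](OC(=O)CC(C)=C(C)C)C1=CC(=O)c2c(O)ccc(O)c2C1=O | target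

Total step count: 13.
Longest linear sequence: 10 steps (steps 3, 4, 5, 6, 7, 8, 9, 10, 11 and 13).

Steps most likely to fail

Step 9. The ring closure may lose regioselectivity through attack of the enol ether at C1. The gold-activated alkyne may instead be captured by the prenyl alkene or by the C8 acetal oxygen, or the enol ether may hydrolyse before it cyclises. The fallback sets out from 5 and comes back at 17. It closes the same C2–C3 bond from the other side through a metal vinylidene. The alkyne then has no propargylic oxygen and no prenyl neighbour, and it can only be attacked at its terminal carbon.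
- Sonogashira coupling of 5 with 8 should give the silylethynyl ketone F1, and K2CO3 in MeOH the ethynyl ketone F2.
- A boron aldol reaction of F2 follows, using Et3N and the antipode of Ipc2BCl that delivers the (R)-carbinol. The partner is 4-methylpent-3-enal F3, made by Dess–Martin oxidation of commercial 4-methylpent-3-en-1-ol. This should give the β-hydroxy ketone F4.
- TBSOTf and Et3N should convert F4 into the (Z)-silyl enol ether F5, whose carbinol is silylated as well.
- W(CO)5(thf), generated from W(CO)6 by irradiation in THF, should turn the terminal alkyne into a vinylidene. Its 6π-electrocyclisation with the C1=C2 enol ether across the C4a–C8a bond joins C2 to C3 and gives the 1-silyloxynaphthalene F6.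
- The conditions of step 10 then lead through the 1-naphthol F7, whose para position C4 is less hindered than C1 of 16, to 17.

Step 10. Oxygen transfer to the hindered C1 position may be slow, so that ortho-oxygenation at C3 or oxidative dimerisation of the naphthoxyl radical takes over. The fallback sets out from 15 (desilylated to 16 as before) and comes back at 18. It replaces the radical aerobic path by two successive two-electron oxidative dearomatisations.
- PhI(OAc)2 (2 equiv) in MeOH should first give the methoxynaphthol F8 by para capture of the phenoxenium ion by methanol.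
- A second oxidation in the same flask should then give the quinone monoketal F9.
- The aqueous acid of step 11 hydrolyses the ketal together with the MOM and TBS groups to 18.

Step 11. The free C1′ hydroxyl may add to the prenyl alkene under acid, and the unmasked naphthazarin may polymerise on long exposure. The fallback sets out from 17 and comes back at 21. It changes the order of events so that the free carbinol never meets acid.
- HF·pyridine in THF should give the bis-MOM alcohol F10.
- Steglich esterification of F10 with 20 should give the bis-MOM ester F11.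
- The same dilute aqueous HCl in THF then removes only the two peri MOM groups from the acylated compound and gives 21.

Further compounds
F1 | step 9 | 1-{3,6-bis(methoxymethoxy)-2-[(trimethylsilyl)ethynyl]phenyl}ethan-1-one | CC(=O)c1c(C#C[Si](C)(C)C)c(OCOC)ccc1OCOC
F2 | step 9 | 1-[2-ethynyl-3,6-bis(methoxymethoxy)phenyl]ethan-1-one | CC(=O)c1c(C#C)c(OCOC)ccc1OCOC
F3 | step 9 | 4-methylpent-3-enal | CC(C)=CCC=O
F4 | step 9 | (3R)-1-[2-ethynyl-3,6-bis(methoxymethoxy)phenyl]-3-hydroxy-6-methylhept-5-en-1-one | CC(C)=CC[C@@H](O)CC(=O)c1c(C#C)c(OCOC)ccc1OCOC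
F5 | step 9 | 2-[(1Z,3R)-1,3-bis(tert-butyldimethylsilyloxy)-6-methylhepta-1,5-dien-1-yl]-3-ethynyl-1,4-bis(methoxymethoxy)benzene | CC(C)=CC[C@@H](O[Si](C)(C)C(C)(C)C)/C=C(\O[Si](C)(C)C(C)(C)C)c1c(C#C)c(OCOC)ccc1OCOC
F6 | step 9 | 1-(tert-butyldimethylsilyloxy)-2-[(1R)-1-(tert-butyldimethylsilyloxy)-4-methylpent-3-en-1-yl]-5,8-bis(methoxymethoxy)naphthalene | CC(C)=CC[C@@H](O[Si](C)(C)C(C)(C)C)c1ccc2c(OCOC)ccc(OCOC)c2c1O[Si](C)(C)C(C)(C)C
F7 | step 9 | 2-[(1R)-1-(tert-butyldimethylsilyloxy)-4-methylpent-3-en-1-yl]-5,8-bis(methoxymethoxy)naphthalen-1-ol | CC(C)=CC[C@@H](O[Si](C)(C)C(C)(C)C)c1ccc2c(OCOC)ccc(OCOC)c2c1O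
F8 | step 10 | 2-[(1R)-1-(tert-butyldimethylsilyloxy)-4-methylpent-3-en-1-yl]-1-methoxy-5,8-bis(methoxymethoxy)naphthalen-4-ol (target numbering) | CC(C)=CC[C@@H](O[Si](C)(C)C(C)(C)C)c1cc(O)c2c(OCOC)ccc(OCOC)c2c1OC
F9 | step 10 | 3-[(1R)-1-(tert-butyldimethylsilyloxy)-4-methylpent-3-en-1-yl]-4,4-dimethoxy-5,8-bis(methoxymethoxy)naphthalen-1(4H)-one | CC(C)=CC[C@@H](O[Si](C)(C)C(C)(C)C)C1=CC(=O)c2c(OCOC)ccc(OCOC)c2C1(OC)OC
F10 | step 11 | 2-[(1R)-1-hydroxy-4-methylpent-3-en-1-yl]-5,8-bis(methoxymethoxy)naphthalene-1,4-dione | CC(C)=CC[C@@H](O)C1=CC(=O)c2c(OCOC)ccc(OCOC)c2C1=O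
F11 | step 11 | (1R)-1-[5,8-bis(methoxymethoxy)-1,4-dioxo-1,4-dihydronaphthalen-2-yl]-4-methylpent-3-en-1-yl 3,4-dimethylpent-3-enoate | CC(C)=CC[C@@H](OC(=O)CC(C)=C(C)C)C1=CC(=O)c2c(OCOC)ccc(OCOC)c2C1=O
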